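**Plan**

- Numbering: chroman-2-one locants, unprimed for the 5,7-dihydroxy unit (benzo ring A), primed for the 5,6,7,8-tetrahydroxy unit (benzo ring B).
- Cuts, in order: the eight O–CH3 bonds; O1'–C2' (lactone ring B); then in one operation O1–C2, C2–C3 and C3'–C2' (lactone ring A and both carbonyl carbons, back to a Z C3=C3' alkene, two CO and methanol); then C3–C4 and C3'–C4' (back to an acetylene unit and two quinone methides).
- Enabling feature: the C2–C3–C3'–C2' succinate core is erythro (3R,3'S) between two like centres C4 and C4' (both R). This is what syn addition of two carbonyl carbons to a Z C3=C3' alkene must give, and it makes the lactone on ring A 3,4-trans and the lactone on ring B 3',4'-cis.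
- Forward: a silylethynyl boronate is joined to the ring B quinone methide (C3'–C4') and the ring B phenol is benzylated. The derived alkynyl boronate is joined to the ring A quinone methide (C3–C4). Semihydrogenation, carbonylative closure of lactone ring A, debenzylative closure of lactone ring B and ether cleavage follow.
- Stereochemistry: C4' and C4 come from the same enantiomer of a biphenol catalyst, the Z geometry from syn hydrogenation, C3 from C4 (1,3-allylic strain plus delivery of C2 by the tethered ring A oxygen), and C3' from the syn-specific addition.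

Key step: step 10

Assumption: one enantiomer of 3,3'-dibromo-1,1'-bi-2-naphthol is taken to deliver the alkynyl group to the quinone methide face that gives the centres drawn in steps 5 and 8; it is found in a first experiment and used in both steps.

**Route**

Step 1
Reactants: 1 1,2,3,4-tetramethoxybenzene
Product: 4 2,3,4,5-tetramethoxyphenol, via aryllithium 2 (not isolated), via dimethyl arylboronate 3 (not isolated)
Conditions: n-BuLi, TMEDA, THF, 0 °C; B(OMe)3, −78 °C to rt; H2O2, aq NaOH, 0 °C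
Reagents that add atoms: hydrogen peroxide, OO
Why: Directed ortho-lithiation next to a methoxy group, borylation and oxidative 1,2-shift of the aryl group from boron to oxygen should place the hydroxyl at one of the two equivalent free ring positions.

Step 2
Reactants: 4 2,3,4,5-tetramethoxyphenol
Product: 5 2-hydroxy-3,4,5,6-tetramethoxybenzaldehyde
Conditions: (CH2O)n, MgCl2, Et3N, MeCN, reflux
Reagents that add atoms: paraformaldehyde (as formaldehyde), C=O
Why: Magnesium-phenoxide-directed ortho-formylation (hydroxymethylation, then hydride transfer to a second formaldehyde) can only take place at the single free position, which is ortho to the hydroxyl.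

Step 3
Reactants: 5 2-hydroxy-3,4,5,6-tetramethoxybenzaldehyde; 6 (4-methoxyphenyl)magnesium bromide
Product: 8 2-[ethoxy(4-methoxyphenyl)methyl]-3,4,5,6-tetramethoxyphenol (racemic), via benzhydrol 7 (not isolated)
Conditions: 6 (2.3 equiv), THF, 0 °C; aq NH4Cl; then EtOH, PPTS (cat.), rt
Reagents that add atoms: ethanol, CCO
Why: Grignard addition to the aldehyde (the first equivalent is spent on the phenol) gives the benzhydrol, and solvolysis through its stabilised benzylic cation exchanges hydroxyl for ethoxy; the racemic centre does not matter because it is erased at the quinone methide stage.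

Step 4
Reactants: 9 ethynyltrimethylsilane
Product: 12 diisopropyl [(trimethylsilyl)ethynyl]boronate, via lithium acetylide 10 (not isolated), via lithium alkynylborate 11 (not isolated)
Conditions: n-BuLi, Et2O, −78 °C; B(OiPr)3, −78 °C; HCl in Et2O, −78 °C to rt; filtration, distillation
Reagents that add atoms: triisopropyl borate, CC(C)OB(OC(C)C)OC(C)C
Why: Borylation of a lithium acetylide with a trialkyl borate gives the ate complex, which anhydrous HCl should collapse to the distillable alkynyl boronate.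

Step 5
Reactants: 8 2-[ethoxy(4-methoxyphenyl)methyl]-3,4,5,6-tetramethoxyphenol; 12 diisopropyl [(trimethylsilyl)ethynyl]boronate
Product: 14 2-[(1R)-1-(4-methoxyphenyl)-3-(trimethylsilyl)prop-2-yn-1-yl]-3,4,5,6-tetramethoxyphenol, via ring B quinone methide 13 (not isolated)
Conditions: 12 (1.5 equiv), 3,3'-dibromo-1,1'-bi-2-naphthol (15 mol %, using the enantiomer that gives the 1R product), 4 Å MS, toluene, 25–40 °C; aq work-up
Reagents that add atoms: none
Why: Chiral-biphenol-catalysed conjugate addition of a boronate to an ortho-quinone methide formed in situ by loss of ethanol: boron bound to the phenolic oxygen and to the biphenol should hand the alkynyl group to one face of the methide carbon through a six-membered array, so the catalyst sets C4' (4'R in the target).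

Step 6
Reactants: 14 2-[(1R)-1-(4-methoxyphenyl)-3-(trimethylsilyl)prop-2-yn-1-yl]-3,4,5,6-tetramethoxyphenol
Product: 16 1-(benzyloxy)-2,3,4,5-tetramethoxy-6-[(1R)-1-(4-methoxyphenyl)prop-2-yn-1-yl]benzene, via silylated benzyl ether 15 (not isolated)
Conditions: BnBr, K2CO3, DMF, 40 °C; then MeOH, rt
Reagents that add atoms: benzyl bromide, BrCc1ccccc1
Why: Williamson etherification of the phenol followed by methanolysis of the alkynyl–silicon bond under the same mild carbonate base, which should leave the propargylic C4' centre untouched.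

Step 7
Reactants: 17 2-hydroxy-4,6-dimethoxybenzaldehyde; 6 (4-methoxyphenyl)magnesium bromide
Product: 19 2-[ethoxy(4-methoxyphenyl)methyl]-3,5-dimethoxyphenol (racemic), via benzhydrol 18 (not isolated)
Conditions: 6 (2.3 equiv), THF, 0 °C; aq NH4Cl; then EtOH, AcOH (cat.), rt
Reagents that add atoms: ethanol, CCO
Why: Grignard addition and solvolytic etherification as in step 3, run dilute and nearly neutral because the free positions of ring A are nucleophilic.

Step 8
Reactants: 16 1-(benzyloxy)-2,3,4,5-tetramethoxy-6-[(1R)-1-(4-methoxyphenyl)prop-2-yn-1-yl]benzene; 19 2-[ethoxy(4-methoxyphenyl)methyl]-3,5-dimethoxyphenol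
Product: 24 2-[(1S,4S)-4-[2-(benzyloxy)-3,4,5,6-tetramethoxyphenyl]-1,4-bis(4-methoxyphenyl)but-2-yn-1-yl]-3,5-dimethoxyphenol, via lithium acetylide 20 (not isolated), via lithium alkynylborate 21 (not isolated), via alkynyl boronate 22 (not isolated), via ring A quinone methide 23 (not isolated)
Conditions: n-BuLi (1.0 equiv), THF, −78 °C; B(OiPr)3; HCl in Et2O, −78 °C to rt; filter, evaporate; then 19 (1.3 equiv), 3,3'-dibromo-1,1'-bi-2-naphthol (15 mol %, the enantiomer that furnishes the drawn configuration), 4 Å MS, toluene, 25–40 °C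
Reagents that add atoms: none
Why: The same boronate conjugate addition to an ortho-quinone methide as in step 5, after acetylide borylation in the flask: the same catalyst enantiomer should set C4 because both centres carry the same three kinds of substituent in the same spatial order (the S descriptors only reflect the internal alkyne outranking the anisyl group), and the phenol set free is the ring A hydroxyl that the key step needs.

Step 9
Reactants: 24 2-[(1S,4S)-4-[2-(benzyloxy)-3,4,5,6-tetramethoxyphenyl]-1,4-bis(4-methoxyphenyl)but-2-yn-1-yl]-3,5-dimethoxyphenol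
Product: 25 2-[(1R,2Z,4R)-4-[2-(benzyloxy)-3,4,5,6-tetramethoxyphenyl]-1,4-bis(4-methoxyphenyl)but-2-en-1-yl]-3,5-dimethoxyphenol
Conditions: H2 (1 atm), Pd/CaCO3 poisoned with Pb(OAc)2 (Lindlar catalyst), quinoline, EtOAc, rt
Reagents that add atoms: none
Why: Lindlar semihydrogenation adds H2 syn and should stop at the Z alkene, leaving the benzyl ether and both benzylic centres untouched.

Step 10
Reactants: 25 2-[(1R,2Z,4R)-4-[2-(benzyloxy)-3,4,5,6-tetramethoxyphenyl]-1,4-bis(4-methoxyphenyl)but-2-en-1-yl]-3,5-dimethoxyphenol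
Product: 26 methyl (2S,3R)-3-[2-(benzyloxy)-3,4,5,6-tetramethoxyphenyl]-2-[(3R,4R)-5,7-dimethoxy-4-(4-methoxyphenyl)-2-oxo-3,4-dihydro-2H-chromen-3-yl]-3-(4-methoxyphenyl)propanoate
Conditions: Pd(OAc)2 (10 mol %), p-benzoquinone (2 equiv), NaOAc (0.5 equiv), CO (40 bar), MeOH/THF 1:4, 40 °C
Reagents that add atoms: carbon monoxide, [C-]#[O+]; methanol, CO
Why: Proposed new method: the ring A phenoxide on divalent palladium should take up CO to give an aryloxycarbonyl palladium unit whose C2–Pd bond adds syn across the Z C3=C3' alkene (6-exo-trig migratory insertion, closing lactone ring A), after which the C3' alkyl palladium, held as a five-membered chelate by the new lactone carbonyl, inserts a second CO with retention and methanolysis of the acyl releases the C2' ester and zerovalent palladium, which p-benzoquinone returns to the divalent state. The closest known reaction types are the syn-specific oxidative bis-alkoxycarbonylation of 1,2-disubstituted alkenes to succinates with divalent palladium and benzoquinone, the oxidative cyclocarbonylation of 2-vinylphenols to coumarins and the carbonylative lactonisation of 2-allylphenols. C3 is controlled by C4: 1,3-allylic strain in the Z alkene holds the C4–H bond in the alkene plane, so the tethered ring A oxygen can bring C2 only to the face on which ring A lies, which gives the 3,4-trans lactone (3R). C3' follows from the syn stereospecificity of the addition to the Z alkene, which gives the erythro (3R,3'S) core. The step needs face selectivity (secured by C4 and the tether), initiation from ring A and not from ring B (secured by the benzyl ether on the only other phenolic oxygen) and CO capture faster than beta-hydride loss or phenol oxypalladation (favoured by the carbonyl chelate in the substrate, by high CO pressure and by acetate-ligated palladium).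

Step 11
Reactants: 26 methyl (2S,3R)-3-[2-(benzyloxy)-3,4,5,6-tetramethoxyphenyl]-2-[(3R,4R)-5,7-dimethoxy-4-(4-methoxyphenyl)-2-oxo-3,4-dihydro-2H-chromen-3-yl]-3-(4-methoxyphenyl)propanoate
Product: 28 (3R,4R)-5,7-dimethoxy-4-(4-methoxyphenyl)-3-[(3S,4R)-5,6,7,8-tetramethoxy-4-(4-methoxyphenyl)-2-oxo-3,4-dihydro-2H-chromen-3-yl]-3,4-dihydro-2H-chromen-2-one, via free ring B phenol 27 (not isolated)
Conditions: H2 (1 atm), Pd/C, EtOAc, rt; filter; then TsOH·H2O (cat.), toluene, 60 °C
Reagents that add atoms: none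
Why: Hydrogenolysis of the benzyl ether frees the O1' phenol, and acid-catalysed intramolecular transesterification of the C2' methyl ester (6-exo-trig at the ester carbon) closes lactone ring B; C3' and C4' are already fixed, so the 3',4'-cis lactone results without a new stereocentre.

Step 12
Reactants: 28 (3R,4R)-5,7-dimethoxy-4-(4-methoxyphenyl)-3-[(3S,4R)-5,6,7,8-tetramethoxy-4-(4-methoxyphenyl)-2-oxo-3,4-dihydro-2H-chromen-3-yl]-3,4-dihydro-2H-chromen-2-one
Product: 29 (3R,4R)-5,7-dihydroxy-4-(4-hydroxyphenyl)-3-[(3S,4R)-5,6,7,8-tetrahydroxy-4-(4-hydroxyphenyl)-2-oxo-3,4-dihydro-2H-chromen-3-yl]-3,4-dihydro-2H-chromen-2-one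
Conditions: BBr3 (excess), CH2Cl2, −78 °C to rt; degassed water quench and work-up under argon
Reagents that add atoms: none
Why: Lewis-acid cleavage of aryl methyl ethers with BBr3 (bromide attack on the methyl of the boron-bound ether) should remove all eight methyl groups while the two aryl lactones survive or re-close on acidic work-up; exclusion of oxygen protects the tetrahydroxy ring B.

**Compound list**

1 | 1,2,3,4-tetramethoxybenzene | COc1ccc(OC)c(OC)c1OC | starting material
2 | (2,3,4,5-tetramethoxyphenyl)lithium | [Li]c1cc(OC)c(OC)c(OC)c1OC | intermediate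
3 | dimethyl (2,3,4,5-tetramethoxyphenyl)boronate | COB(OC)c1cc(OC)c(OC)c(OC)c1OC | intermediate
4 | 2,3,4,5-tetramethoxyphenol | COc1cc(O)c(OC)c(OC)c1OC | intermediate
5 | 2-hydroxy-3,4,5,6-tetramethoxybenzaldehyde | O=Cc1c(O)c(OC)c(OC)c(OC)c1OC | intermediate
6 | (4-methoxyphenyl)magnesium bromide | COc1ccc([Mg]Br)cc1 | starting material
7 | 2-[hydroxy(4-methoxyphenyl)methyl]-3,4,5,6-tetramethoxyphenol (racemic) | OC(c1ccc(OC)cc1)c1c(O)c(OC)c(OC)c(OC)c1OC | intermediate
8 | 2-[ethoxy(4-methoxyphenyl)methyl]-3,4,5,6-tetramethoxyphenol (racemic) | CCOC(c1ccc(OC)cc1)c1c(O)c(OC)c(OC)c(OC)c1OC | intermediate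
9 | ethynyltrimethylsilane | C#C[Si](C)(C)C | starting material
10 | lithium (trimethylsilyl)acetylide | [Li]C#C[Si](C)(C)C | intermediate
11 | lithium triisopropoxy[(trimethylsilyl)ethynyl]borate | [Li+].CC(C)O[B-](OC(C)C)(OC(C)C)C#C[Si](C)(C)C | intermediate
12 | diisopropyl [(trimethylsilyl)ethynyl]boronate | CC(C)OB(OC(C)C)C#C[Si](C)(C)C | intermediate
13 | 2,3,4,5-tetramethoxy-6-[(4-methoxyphenyl)methylidene]cyclohexa-2,4-dien-1-one (ring B ortho-quinone methide) | O=C1C(OC)=C(OC)C(OC)=C(OC)C1=Cc1ccc(OC)cc1 | intermediate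
14 | 2-[(1R)-1-(4-methoxyphenyl)-3-(trimethylsilyl)prop-2-yn-1-yl]-3,4,5,6-tetramethoxyphenol | COc1c(OC)c(OC)c(O)c([C@@H](c2ccc(OC)cc2)C#C[Si](C)(C)C)c1OC | intermediate
15 | {(3R)-3-[2-(benzyloxy)-3,4,5,6-tetramethoxyphenyl]-3-(4-methoxyphenyl)prop-1-yn-1-yl}trimethylsilane | COc1c(OC)c(OC)c(OCc2ccccc2)c([C@@H](c2ccc(OC)cc2)C#C[Si](C)(C)C)c1OC | intermediate
16 | 1-(benzyloxy)-2,3,4,5-tetramethoxy-6-[(1R)-1-(4-methoxyphenyl)prop-2-yn-1-yl]benzene | COc1c(OC)c(OC)c(OCc2ccccc2)c([C@@H](c2ccc(OC)cc2)C#C)c1OC | intermediate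
17 | 2-hydroxy-4,6-dimethoxybenzaldehyde | O=Cc1c(O)cc(OC)cc1OC | starting material
18 | 2-[hydroxy(4-methoxyphenyl)methyl]-3,5-dimethoxyphenol (racemic) | OC(c1ccc(OC)cc1)c1c(O)cc(OC)cc1OC | intermediate
19 | 2-[ethoxy(4-methoxyphenyl)methyl]-3,5-dimethoxyphenol (racemic) | CCOC(c1ccc(OC)cc1)c1c(O)cc(OC)cc1OC | intermediate
20 | {(3S)-3-[2-(benzyloxy)-3,4,5,6-tetramethoxyphenyl]-3-(4-methoxyphenyl)prop-1-yn-1-yl}lithium | COc1c(OC)c(OC)c(OCc2ccccc2)c([C@@H](c2ccc(OC)cc2)C#C[Li])c1OC | intermediate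
21 | lithium {(3S)-3-[2-(benzyloxy)-3,4,5,6-tetramethoxyphenyl]-3-(4-methoxyphenyl)prop-1-yn-1-yl}triisopropoxyborate | [Li+].COc1c(OC)c(OC)c(OCc2ccccc2)c([C@@H](c2ccc(OC)cc2)C#C[B-](OC(C)C)(OC(C)C)OC(C)C)c1OC | intermediate
22 | diisopropyl {(3S)-3-[2-(benzyloxy)-3,4,5,6-tetramethoxyphenyl]-3-(4-methoxyphenyl)prop-1-yn-1-yl}boronate | COc1c(OC)c(OC)c(OCc2ccccc2)c([C@@H](c2ccc(OC)cc2)C#CB(OC(C)C)OC(C)C)c1OC | intermediate
23 | 3,5-dimethoxy-6-[(4-methoxyphenyl)methylidene]cyclohexa-2,4-dien-1-one (ring A ortho-quinone methide) | O=C1C=C(OC)C=C(OC)C1=Cc1ccc(OC)cc1 | intermediate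
24 | 2-[(1S,4S)-4-[2-(benzyloxy)-3,4,5,6-tetramethoxyphenyl]-1,4-bis(4-methoxyphenyl)but-2-yn-1-yl]-3,5-dimethoxyphenol | COc1cc(O)c([C@@H](c2ccc(OC)cc2)C#C[C@H](c2ccc(OC)cc2)c2c(OCc3ccccc3)c(OC)c(OC)c(OC)c2OC)c(OC)c1 | intermediate
25 | 2-[(1R,2Z,4R)-4-[2-(benzyloxy)-3,4,5,6-tetramethoxyphenyl]-1,4-bis(4-methoxyphenyl)but-2-en-1-yl]-3,5-dimethoxyphenol | COc1cc(O)c(c(OC)c1)[C@@H](c1ccc(OC)cc1)/C=C\[C@H](c1ccc(OC)cc1)c1c(OCc2ccccc2)c(OC)c(OC)c(OC)c1OC | intermediate
26 | methyl (2S,3R)-3-[2-(benzyloxy)-3,4,5,6-tetramethoxyphenyl]-2-[(3R,4R)-5,7-dimethoxy-4-(4-methoxyphenyl)-2-oxo-3,4-dihydro-2H-chromen-3-yl]-3-(4-methoxyphenyl)propanoate | O=C1Oc2cc(OC)cc(OC)c2[C@@H](c2ccc(OC)cc2)[C@@H]1[C@H]([C@H](c1ccc(OC)cc1)c1c(OCc2ccccc2)c(OC)c(OC)c(OC)c1OC)C(=O)OC | intermediate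
27 | methyl (2S,3R)-2-[(3R,4R)-5,7-dimethoxy-4-(4-methoxyphenyl)-2-oxo-3,4-dihydro-2H-chromen-3-yl]-3-(2-hydroxy-3,4,5,6-tetramethoxyphenyl)-3-(4-methoxyphenyl)propanoate | O=C1Oc2cc(OC)cc(OC)c2[C@@H](c2ccc(OC)cc2)[C@@H]1[C@H]([C@H](c1ccc(OC)cc1)c1c(O)c(OC)c(OC)c(OC)c1OC)C(=O)OC | intermediate
28 | (3R,4R)-5,7-dimethoxy-4-(4-methoxyphenyl)-3-[(3S,4R)-5,6,7,8-tetramethoxy-4-(4-methoxyphenyl)-2-oxo-3,4-dihydro-2H-chromen-3-yl]-3,4-dihydro-2H-chromen-2-one | O=C1Oc2cc(OC)cc(OC)c2[C@@H](c2ccc(OC)cc2)[C@@H]1[C@H]1C(=O)Oc2c(OC)c(OC)c(OC)c(OC)c2[C@H]1c1ccc(OC)cc1 | intermediate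
29 | (3R,4R)-5,7-dihydroxy-4-(4-hydroxyphenyl)-3-[(3S,4R)-5,6,7,8-tetrahydroxy-4-(4-hydroxyphenyl)-2-oxo-3,4-dihydro-2H-chromen-3-yl]-3,4-dihydro-2H-chromen-2-one | O=C1Oc2cc(O)cc(O)c2[C@@H](c2ccc(O)cc2)[C@@H]1[C@H]1C(=O)Oc2c(O)c(O)c(O)c(O)c2[C@H]1c1ccc(O)cc1 | target

**Step count**

Total: 12 steps. Longest linear sequence: 10 steps (steps 1, 2, 3, 5, 6, 8, 9, 10, 11, 12, from 1 to 29).

**Steps most likely to fail**

1. Step 10. What may go wrong:
   - Methanol may outcompete the phenol at palladium, giving intermolecular methoxycarbonylation or a mixed carbonate.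
   - The phenol oxygen may attack the coordinated alkene first (5-exo oxypalladation to a dihydrobenzofuran).
   - The C3' alkyl palladium may lose a beta-hydride before it takes up CO.
   - Insertion into the crowded alkene may be too slow.

   Fallback, from 25 back to 26, by known chemistry. The ring A phenol is silylated (TBSCl, imidazole, DMF) to tert-butyl{2-[(1R,2Z,4R)-4-[2-(benzyloxy)-3,4,5,6-tetramethoxyphenyl]-1,4-bis(4-methoxyphenyl)but-2-en-1-yl]-3,5-dimethoxyphenoxy}dimethylsilane F1. F1 is submitted to the intermolecular, syn-specific oxidative bis-methoxycarbonylation of 1,2-disubstituted alkenes (Pd(OCOCF3)2 with a bis(arylimino)acenaphthene ligand, TsOH, p-benzoquinone, CO 4 bar, MeOH/THF). This should give the erythro diester dimethyl (2R,3S)-2-[(R)-{2-[(tert-butyldimethylsilyl)oxy]-4,6-dimethoxyphenyl}(4-methoxyphenyl)methyl]-3-[(R)-[2-(benzyloxy)-3,4,5,6-tetramethoxyphenyl](4-methoxyphenyl)methyl]butanedioate F2 together with its face isomer, to be separated by chromatography. Buffered fluoride (Bu4NF, AcOH, THF) then frees the ring A phenol, which should close on the nearer C2 ester and so return to 26.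

2. Step 8. What may go wrong:
   - The electron-rich ring A quinone methide may be consumed by self-condensation at its free ring positions, because it meets the valuable boronate only in near-stoichiometric amount.
   - The boronate may be protodeboronated by the alcohols set free.
   - Catalyst control at C4 may be incomplete.

   Fallback, from 19 and 12 back to 24, with the order of the two unions reversed so that the large boronate meets the fully substituted ring B quinone methide. An excess of 12 is added to 19 under the same catalyst to give 3,5-dimethoxy-2-[(1R)-1-(4-methoxyphenyl)-3-(trimethylsilyl)prop-2-yn-1-yl]phenol F3. MOMCl and iPr2NEt give {(3R)-3-[2,4-dimethoxy-6-(methoxymethoxy)phenyl]-3-(4-methoxyphenyl)prop-1-yn-1-yl}trimethylsilane F4, and K2CO3 in MeOH gives 1,5-dimethoxy-3-(methoxymethoxy)-2-[(1R)-1-(4-methoxyphenyl)prop-2-yn-1-yl]benzene F5. F5 is taken through {(3S)-3-[2,4-dimethoxy-6-(methoxymethoxy)phenyl]-3-(4-methoxyphenyl)prop-1-yn-1-yl}lithium F6 and lithium {(3S)-3-[2,4-dimethoxy-6-(methoxymethoxy)phenyl]-3-(4-methoxyphenyl)prop-1-yn-1-yl}triisopropoxyborate F7 to diisopropyl {(3S)-3-[2,4-dimethoxy-6-(methoxymethoxy)phenyl]-3-(4-methoxyphenyl)prop-1-yn-1-yl}boronate F8, as in step 8. F8 is added to 8 (via 13) under the same catalyst to give 2-[(1S,4S)-4-[2,4-dimethoxy-6-(methoxymethoxy)phenyl]-1,4-bis(4-methoxyphenyl)but-2-yn-1-yl]-3,4,5,6-tetramethoxyphenol F9. Benzylation (BnBr, K2CO3, DMF) gives 1-(benzyloxy)-2-[(1S,4S)-4-[2,4-dimethoxy-6-(methoxymethoxy)phenyl]-1,4-bis(4-methoxyphenyl)but-2-yn-1-yl]-3,4,5,6-tetramethoxybenzene F10, and HCl in MeOH at rt removes the methoxymethyl group and returns to 24.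

3. Step 12. What may go wrong:
   - Cleavage of the flanked methoxy groups at C5, C5' and C8' may be incomplete.
   - The Lewis acid may open a lactone.
   - The tetrahydroxy ring B may be oxidised by air during isolation, leaving an inseparable mixture of polyphenols.

   Fallback, from 28 back to 29, by derivatisation and release instead of direct isolation. The crude product of the BBr3 treatment is acetylated without purification (Ac2O, pyridine) to the air-stable octaacetate (3R,4R)-5,7-diacetoxy-4-(4-acetoxyphenyl)-3-[(3S,4R)-5,6,7,8-tetraacetoxy-4-(4-acetoxyphenyl)-2-oxo-3,4-dihydro-2H-chromen-3-yl]-3,4-dihydro-2H-chromen-2-one F11, which is purified by chromatography or crystallisation. The acetates are then removed by acid-catalysed methanolysis (AcCl in MeOH, 0 °C to rt, argon), followed by evaporation and brief warming with catalytic TsOH in toluene so that any opened lactone re-closes, to give 29.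

**Further compounds**

F1 | step 10 | tert-butyl{2-[(1R,2Z,4R)-4-[2-(benzyloxy)-3,4,5,6-tetramethoxyphenyl]-1,4-bis(4-methoxyphenyl)but-2-en-1-yl]-3,5-dimethoxyphenoxy}dimethylsilane | COc1cc(O[Si](C)(C)C(C)(C)C)c(c(OC)c1)[C@@H](c1ccc(OC)cc1)/C=C\[C@H](c1ccc(OC)cc1)c1c(OCc2ccccc2)c(OC)c(OC)c(OC)c1OC
F2 | step 10 | dimethyl (2R,3S)-2-[(R)-{2-[(tert-butyldimethylsilyl)oxy]-4,6-dimethoxyphenyl}(4-methoxyphenyl)methyl]-3-[(R)-[2-(benzyloxy)-3,4,5,6-tetramethoxyphenyl](4-methoxyphenyl)methyl]butanedioate | COC(=O)[C@H]([C@H](c1ccc(OC)cc1)c1c(O[Si](C)(C)C(C)(C)C)cc(OC)cc1OC)[C@H]([C@H](c1ccc(OC)cc1)c1c(OCc2ccccc2)c(OC)c(OC)c(OC)c1OC)C(=O)OC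
F3 | step 8 | 3,5-dimethoxy-2-[(1R)-1-(4-methoxyphenyl)-3-(trimethylsilyl)prop-2-yn-1-yl]phenol | COc1cc(O)c([C@@H](c2ccc(OC)cc2)C#C[Si](C)(C)C)c(OC)c1
F4 | step 8 | {(3R)-3-[2,4-dimethoxy-6-(methoxymethoxy)phenyl]-3-(4-methoxyphenyl)prop-1-yn-1-yl}trimethylsilane | COCOc1cc(OC)cc(OC)c1[C@@H](c1ccc(OC)cc1)C#C[Si](C)(C)C
F5 | step 8 | 1,5-dimethoxy-3-(methoxymethoxy)-2-[(1R)-1-(4-methoxyphenyl)prop-2-yn-1-yl]benzene | COCOc1cc(OC)cc(OC)c1[C@@H](c1ccc(OC)cc1)C#C
F6 | step 8 | {(3S)-3-[2,4-dimethoxy-6-(methoxymethoxy)phenyl]-3-(4-methoxyphenyl)prop-1-yn-1-yl}lithium | COCOc1cc(OC)cc(OC)c1[C@@H](c1ccc(OC)cc1)C#C[Li]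
F7 | step 8 | lithium {(3S)-3-[2,4-dimethoxy-6-(methoxymethoxy)phenyl]-3-(4-methoxyphenyl)prop-1-yn-1-yl}triisopropoxyborate | [Li+].COCOc1cc(OC)cc(OC)c1[C@@H](c1ccc(OC)cc1)C#C[B-](OC(C)C)(OC(C)C)OC(C)C
F8 | step 8 | diisopropyl {(3S)-3-[2,4-dimethoxy-6-(methoxymethoxy)phenyl]-3-(4-methoxyphenyl)prop-1-yn-1-yl}boronate | COCOc1cc(OC)cc(OC)c1[C@@H](c1ccc(OC)cc1)C#CB(OC(C)C)OC(C)C
F9 | step 8 | 2-[(1S,4S)-4-[2,4-dimethoxy-6-(methoxymethoxy)phenyl]-1,4-bis(4-methoxyphenyl)but-2-yn-1-yl]-3,4,5,6-tetramethoxyphenol | COCOc1cc(OC)cc(OC)c1[C@@H](c1ccc(OC)cc1)C#C[C@H](c1ccc(OC)cc1)c1c(O)c(OC)c(OC)c(OC)c1OC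
F10 | step 8 | 1-(benzyloxy)-2-[(1S,4S)-4-[2,4-dimethoxy-6-(methoxymethoxy)phenyl]-1,4-bis(4-methoxyphenyl)but-2-yn-1-yl]-3,4,5,6-tetramethoxybenzene | COCOc1cc(OC)cc(OC)c1[C@@H](c1ccc(OC)cc1)C#C[C@H](c1ccc(OC)cc1)c1c(OCc2ccccc2)c(OC)c(OC)c(OC)c1OC
F11 | step 12 | (3R,4R)-5,7-diacetoxy-4-(4-acetoxyphenyl)-3-[(3S,4R)-5,6,7,8-tetraacetoxy-4-(4-acetoxyphenyl)-2-oxo-3,4-dihydro-2H-chromen-3-yl]-3,4-dihydro-2H-chromen-2-one | O=C1Oc2cc(OC(C)=O)cc(OC(C)=O)c2[C@@H](c2ccc(OC(C)=O)cc2)[C@@H]1[C@H]1C(=O)Oc2c(OC(C)=O)c(OC(C)=O)c(OC(C)=O)c(OC(C)=O)c2[C@H]1c1ccc(OC(C)=O)cc1
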